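**Retrosynthetic overview**
1. Target 18 ⇐ vinyl ketol 16: the C6 hydroxymethyl comes from a C5 vinyl group (ozonolysis, reduction); C16 is set by kinetic protonation of a C15–C16 silyl enol ether.
2. Ring D (C13–C16, bridgehead 13-OH) ⇐ intramolecular aldol of a C8 propanoyl group onto the C13 ketone; quaternary C8 ⇐ C-acylation of the lactone enolate.
3. Lactone ring, joining rings A and C ⇐ key C20–O bond: carboxylate oxa-Michael addition of acid 9 to α-methylene enone 6, relayed into C9–C10 Michael closure (formal [4+2]).
4. Enone 6 ⇐ 4,4-dimethylcyclohex-2-en-1-one (asymmetric vinyl addition sets C5); acid 9 ⇐ 1,4-dioxaspiro[4.5]decan-7-one.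
5. Ring order: rings A and C are bought as carbocycles; lactone ring (step 6); ring D (step 8).

Assumption: atoms carry kaurane numbers in every intermediate (ring A = C1–C5, C10; lactone = C7, C8, C9, C10, C20, O; ring C = C8, C9, C11–C14; ring D = C8, C14, C13, C16, C15; C17 = methyl on C16). Compounds 1 and 7 and solutions of LiN(i-Pr)2 and LiN(SiMe3)2 are bought. CIP labels are computed per compound, so a label can change while the geometry stays the same.

**Step 1**
Reactants: 1 4,4-dimethylcyclohex-2-en-1-one
Product: 2 4,4-dimethylcyclohexa-2,5-dien-1-one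
Conditions: DDQ, dioxane, reflux
Reagents that add atoms: none
Why: Quinone dehydrogenation of the enone can only introduce the C5=C6 double bond because C4 is quaternary, and no stereocentre is involved.

**Step 2**
Reactants: 2 4,4-dimethylcyclohexa-2,5-dien-1-one
Product: 3 (5R)-5-ethenyl-4,4-dimethylcyclohex-2-en-1-one
Conditions: CH2=CHBF3K (1.2 equiv), [Rh(cod)2]BF4 (3 mol%), (R)-BINAP, PhMe/H2O, 100 °C
Reagents that add atoms: potassium vinyltrifluoroborate, [K+].C=C[B-](F)(F)F
Why: Rhodium-catalysed asymmetric 1,4-addition of an alkenyl trifluoroborate (Hayashi–Miyaura type) to one of the two homotopic enone units, where the Rh/(R)-BINAP alkenyl complex selects the face and sets C5 as R (ligand antipode chosen by analogy with cyclohex-2-enone) and the hindered mono-adduct reacts further only slowly.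

**Step 3**
Reactants: 3 (5R)-5-ethenyl-4,4-dimethylcyclohex-2-en-1-one
Product: 6 (5R)-5-ethenyl-4,4-dimethyl-6-methylidenecyclohex-2-en-1-one, via Mannich base 4 (not isolated), via methiodide 5 (not isolated)
Conditions: LiN(i-Pr)2, THF, −78 °C; Me2N=CH2 I, −78 to 0 °C; MeI, CH2Cl2, 23 °C; NaHCO3 (aq), 23 °C; product used at once
Reagents that add atoms: N,N-dimethylmethylideneammonium iodide, C=[N+](C)C.[I-]; iodomethane, CI
Why: Kinetic deprotonation is possible only at the CH2 between C1 and C5 (C4 is quaternary), so a Mannich reaction followed by quaternisation and Hofmann-type E1cB elimination gives the exocyclic α-methylene enone without touching C5.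

**Step 4**
Reactants: 7 1,4-dioxaspiro[4.5]decan-7-one
Product: 8 1,4-dioxaspiro[4.5]dec-7-en-7-yl trifluoromethanesulfonate
Conditions: LiN(SiMe3)2, THF, −78 °C; PhNTf2, −78 to 0 °C
Reagents that add atoms: N-phenylbis(trifluoromethanesulfonimide), O=S(=O)(N(c1ccccc1)S(=O)(=O)C(F)(F)F)C(F)(F)F
Why: Enol triflate formation, in which the bulky amide removes a proton from the CH2 remote from the ketal (the CH2 between carbonyl and ketal is hindered) and the enolate is O-sulfonylated.

**Step 5**
Reactants: 8 1,4-dioxaspiro[4.5]dec-7-en-7-yl trifluoromethanesulfonate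
Product: 9 1,4-dioxaspiro[4.5]dec-7-ene-7-carboxylic acid
Conditions: Pd(OAc)2 (5 mol%), Ph2P(CH2)3PPh2, CO (1 atm), Et3N, DMF/H2O, 60 °C; citric acid work-up
Reagents that add atoms: carbon monoxide, [C-]#[O+]; water, O
Why: Palladium-catalysed hydroxycarbonylation (oxidative addition of the vinyl triflate to zerovalent palladium, CO insertion, hydrolysis of the acyl-palladium species) gives the conjugated acid with the double bond fixed at C8=C9.

**Step 6**
Reactants: 6 (5R)-5-ethenyl-4,4-dimethyl-6-methylidenecyclohex-2-en-1-one; 9 1,4-dioxaspiro[4.5]dec-7-ene-7-carboxylic acid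
Product: 11 cis-fused spirolactone (5R,8S,9R,10S) in which ring A [(5R)-5-ethenyl-4,4-dimethyl-1-oxocyclohex-2-ene] is spiro at C10 to the δ-lactone C7(=O)–O–C20H2 and the lactone is cis-fused at C8–C9 (8-H and 9-H cis) to ring C carrying the C13 ethylene ketal, via oxa-Michael ester 10 (not isolated)
Conditions: Mg(OTf)2 (1.2 equiv), i-Pr2NEt (2.5 equiv), 4 Å sieves, CH2Cl2/MeCN, 0 °C, slow addition of 6 (1.3 equiv), then 23 °C; NH4Cl (aq)
Reagents that add atoms: none
Why: Proposed new method: the magnesium carboxylate of 9 adds through oxygen to the terminal CH2 (C20) of the Mg(OTf)2-activated α-methylene enone (reversible oxa-Michael step, resting state 10), and the chelated magnesium enolate is trapped by intramolecular 6-endo Michael addition to the tethered cyclohexenoate, forming C9–C10 anti to the C5 vinyl group and, through a closed chair-like transition state with the ring A carbonyl endo, placing 9-H anti to C1 before protonation gives the cis-fused lactone; the closest known reaction types are MgI2- or TiCl4-promoted halo-Michael/aldol cascades of enones, oxa-Michael/Michael annulations of phenols and base-mediated intramolecular Michael additions, none of which uses a carboxylic acid to build a δ-lactone.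

**Step 7**
Reactants: 11 cis-fused spirolactone (5R,8S,9R,10S)
Product: 13 triketo lactone (5R,8S,9S,10S) in which C8 is quaternary and carries the propanoyl group C15(=O)–C16H2–C17H3 cis to 9-H and C13 is a ketone, via propanoyl ketal 12 (not isolated)
Conditions: LiN(i-Pr)2 (1.1 equiv), THF, −78 °C; EtCOCl, −78 °C; then 1 M HCl, THF, 23 °C
Reagents that add atoms: propanoyl chloride, CCC(Cl)=O; water, O
Why: Claisen-type C-acylation of the lactone enolate, which is attacked in equatorial mode on the face of the former 8-H (the other face is shielded by the axial ketal oxygen and by C10) so that the quaternary C8 (S) is formed with the propanoyl group cis to 9-H, after which aqueous acid hydrolyses the dioxolane to the C13 ketone.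

**Step 8**
Reactants: 13 triketo lactone (5R,8S,9S,10S)
Product: 15 bis-silyl compound (5R,8S,9S,10S,13S) with ring D closed, 13-OSiMe3 at the bridgehead and the silyl enol ether C15(OSiMe3)=C16(CH3), via ketol 14 (not isolated)
Conditions: DBU (0.2 equiv), PhMe, 60 °C; then Et3N, Me3SiOTf, 0 to 23 °C
Reagents that add atoms: trimethylsilyl trifluoromethanesulfonate, C[Si](C)(C)OS(=O)(=O)C(F)(F)F
Why: Intramolecular ketone–ketone aldol addition (5-(enolendo)-exo-trig) of C16 to the C13 carbonyl closes ring D with C13 (S) fixed by the only possible bridging mode from the axial C15 carbonyl, and O-silylation plus soft enolisation of C15 towards C16 makes the closure irreversible and erases the uncontrolled C16 centre.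

**Step 9**
Reactants: 15 bis-silyl compound (5R,8S,9S,10S,13S)
Product: 16 vinyl ketol (5R,8S,9S,10S,13S,16R), the target skeleton with 13-OH, C15 ketone, 16-methyl endo and an ethenyl group on C5 in place of CH2OH
Conditions: Bu4NF (2.5 equiv), AcOH (5 equiv), THF, −78 to −20 °C
Reagents that add atoms: none
Why: Kinetic enolate protonation, in which fluoride releases the C15–C16 enolate and AcOH protonates it on the exo face of the two-carbon bridge (the side of the one-carbon bridge C14; the endo face is screened by the axial 11-H), giving the endo 16-methyl group (16R) and the free 13-OH.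

**Step 10**
Reactants: 16 vinyl ketol (5R,8S,9S,10S,13S,16R)
Product: 18 CNP0533761.1, (5R,8S,9S,10S,13S,16R)-6,13-dihydroxy-1,15-dioxo-6,7-secokaur-2-en-7,20-olide, via aldehyde 17 (not isolated)
Conditions: O3, CH2Cl2, −78 °C; Me2S, −78 to 0 °C; NaBH(OAc)3, AcOH, 0 °C
Reagents that add atoms: ozone, [O-][O+]=O
Why: Chemoselective ozonolysis of the electron-rich monosubstituted vinyl group (the enone C2=C3 is electron-poor and flanked by the gem-dimethyl carbon) gives the C6 aldehyde, which NaBH(OAc)3 reduces in the cold without touching the hindered ketones or epimerising C5.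

**Compound list**
1 | 4,4-dimethylcyclohex-2-en-1-one | CC1(C)CCC(=O)C=C1 | starting material
2 | 4,4-dimethylcyclohexa-2,5-dien-1-one | CC1(C)C=CC(=O)C=C1 | intermediate
3 | (5R)-5-ethenyl-4,4-dimethylcyclohex-2-en-1-one | O=C1C=CC(C)(C)[C@@H](C=C)C1 | intermediate
4 | (5S)-6-[(dimethylamino)methyl]-5-ethenyl-4,4-dimethylcyclohex-2-en-1-one (Mannich base, C6 epimers) | O=C1C=CC(C)(C)[C@@H](C=C)C1CN(C)C | intermediate
5 | [(6S)-6-ethenyl-5,5-dimethyl-2-oxocyclohex-3-en-1-yl]methyl-trimethylammonium iodide (C1 epimers) | O=C1C=CC(C)(C)[C@@H](C=C)C1C[N+](C)(C)C.[I-] | intermediate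
6 | (5R)-5-ethenyl-4,4-dimethyl-6-methylidenecyclohex-2-en-1-one | O=C1C=CC(C)(C)[C@@H](C=C)C1=C | intermediate
7 | 1,4-dioxaspiro[4.5]decan-7-one | O=C1CCCC2(C1)OCCO2 | starting material
8 | 1,4-dioxaspiro[4.5]dec-7-en-7-yl trifluoromethanesulfonate | O=S(=O)(OC1=CCCC2(C1)OCCO2)C(F)(F)F | intermediate
9 | 1,4-dioxaspiro[4.5]dec-7-ene-7-carboxylic acid | OC(=O)C1=CCCC2(C1)OCCO2 | intermediate
10 | [(6S)-6-ethenyl-5,5-dimethyl-2-oxocyclohex-3-en-1-yl]methyl 1,4-dioxaspiro[4.5]dec-7-ene-7-carboxylate (ring C1 unassigned; present as its magnesium enolate) | O=C(OCC1C(=O)C=CC(C)(C)[C@H]1C=C)C1=CCCC2(C1)OCCO2 | intermediate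
11 | cis-fused spirolactone (5R,8S,9R,10S): ring A spiro at C10 to the C7(=O)–O–C20H2 lactone, lactone cis-fused at C8–C9 to ring C with C13 ethylene ketal, 8-H | [C@H]12CC3(OCCO3)CC[C@H]1[C@]1(COC2=O)C(=O)C=CC(C)(C)[C@H]1C=C | intermediate
12 | 8-propanoyl derivative of 11 (5R,8S,9S,10S), C13 ketal retained | CCC(=O)[C@]23CC4(OCCO4)CC[C@H]2[C@]1(COC3=O)C(=O)C=CC(C)(C)[C@H]1C=C | intermediate
13 | triketo lactone (5R,8S,9S,10S): 8-propanoyl, C13 ketone | CCC(=O)[C@]23CC(=O)CC[C@H]2[C@]1(COC3=O)C(=O)C=CC(C)(C)[C@H]1C=C | intermediate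
14 | ketol (5R,8S,9S,10S,13S; C16 epimers): ring D closed, 13-OH, C15 ketone, 16-methyl | CC1C(=O)[C@]23C[C@@]1(O)CC[C@H]2[C@]1(COC3=O)C(=O)C=CC(C)(C)[C@H]1C=C | intermediate
15 | bis-silyl compound (5R,8S,9S,10S,13S): 13-OSiMe3, C15(OSiMe3)=C16(CH3) | CC1=C(O[Si](C)(C)C)[C@]23C[C@@]1(O[Si](C)(C)C)CC[C@H]2[C@]1(COC3=O)C(=O)C=CC(C)(C)[C@H]1C=C | intermediate
16 | vinyl ketol (5R,8S,9S,10S,13S,16R): 13-OH, C15 ketone, 16-methyl endo, C5 ethenyl | C[C@H]1C(=O)[C@]23C[C@@]1(O)CC[C@H]2[C@]1(COC3=O)C(=O)C=CC(C)(C)[C@H]1C=C | intermediate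
17 | aldehyde (5R,8S,9S,10S,13S,16R): as 16 with C5–CHO (C6) | C[C@H]1C(=O)[C@]23C[C@@]1(O)CC[C@H]2[C@]1(COC3=O)C(=O)C=CC(C)(C)[C@H]1C=O | intermediate
18 | CNP0533761.1, (5R,8S,9S,10S,13S,16R)-6,13-dihydroxy-1,15-dioxo-6,7-secokaur-2-en-7,20-olide | C[C@H]1C(=O)[C@]23C[C@@]1(O)CC[C@H]2[C@]1(COC3=O)C(=O)C=CC(C)(C)[C@H]1CO | target

**Step count**
Total: 10 steps. Longest linear sequence: 8 steps (1, 2, 3, 6, 7, 8, 9, 10 from compound 1); steps 4 and 5 make the second fragment.

**Steps most likely to fail**

Step 6 (the proposed annulation). The oxa-Michael equilibrium may stay on the side of 6 + 9, 6 may isomerise to the endocyclic 2-methyl dienone, and the face selectivity at C9 is unproven. The fallback uses known chemistry and sets out from 3. Kinetic enolate formation with LiN(i-Pr)2 and aldol addition to monomeric formaldehyde at −78 °C gives (5S,6R)-5-ethenyl-6-(hydroxymethyl)-4,4-dimethylcyclohex-2-en-1-one F1. Carbodiimide esterification (EDC·HCl, DMAP) with acid 9 gives ester 10 as an isolated compound. Intramolecular Michael addition of its lithium enolate (LiN(SiMe3)2, THF, −78 °C) then closes the lactone, and the fallback comes back to the route at 11.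

Step 7 (C-acylation that creates the quaternary C8 next to the spiro centre). O-acylation or attack on the wrong face is possible. The fallback sets out from 11. Aldol addition of its lithium enolate to propanal gives the 8-(1-hydroxypropyl) spirolactone F2, and oxidation with Dess–Martin periodinane gives 12, where the fallback comes back to the route (aqueous HCl then gives 13).

Step 8 (5-(enolendo) aldol to a strained bridgehead ketol). The equilibrium may favour open 13, or other enolates may compete. The fallback sets out from 11. Acylation of its lithium enolate with acryloyl chloride gives the 8-prop-2-enoyl spirolactone F3, and aqueous HCl removes the ketal to give the 8-prop-2-enoyl 13-ketone F4. A copper hydride reductive aldol cyclisation ([(Ph3P)CuH]6, PhMe, −40 °C) then adds hydride to the unhindered acryloyl terminus and the copper enolate closes on the C13 ketone. This gives ketol 14, where the fallback comes back to the route (silylation to 15 as in step 8).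

**Further compounds**
F1 | step 6 | (5S,6R)-5-ethenyl-6-(hydroxymethyl)-4,4-dimethylcyclohex-2-en-1-one | O=C1C=CC(C)(C)[C@@H](C=C)[C@@H]1CO
F2 | step 7 | 8-(1-hydroxypropyl) spirolactone, C13 ketal retained, carbinol centre unassigned | CCC(O)[C@]23CC4(OCCO4)CC[C@H]2[C@]1(COC3=O)C(=O)C=CC(C)(C)[C@H]1C=C
F3 | step 8 | 8-prop-2-enoyl spirolactone, C13 ketal retained | C=CC(=O)[C@]23CC4(OCCO4)CC[C@H]2[C@]1(COC3=O)C(=O)C=CC(C)(C)[C@H]1C=C
F4 | step 8 | 8-prop-2-enoyl 13-ketone | C=CC(=O)[C@]23CC(=O)CC[C@H]2[C@]1(COC3=O)C(=O)C=CC(C)(C)[C@H]1C=C
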